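The data were computed with constants of no real substance, noise included.

| setting | teal | eta | delta |
|---|---|---|---|
| left-handed substrate | 25 mM | 25 mM | 25 mM |
| right-handed substrate | 25 mM | 25 mM | 25 mM |
| gas | 14 mM (held) | 14 mM (held) | 14 mM (held) |
| free catalyst | 8.5 mol% | 17 mol% | 17 mol% |
| racemization catalyst | 9.4 mol% | 9.4 mol% | 9.4 mol% |
| remark | run made earlier |  |  |
| time |  | 6.0 h | 25 h |

teal run (percent of the left-handed substrate and right-handed substrate together charged)

| time / min | left-handed product / % | right-handed product / % |
|---|---|---|
| 15.0 | 3.2 | 1.9 |
| 30.0 | 5.8 | 0.9 |
| 40.0 | 5.3 | 1.2 |
| 60.0 | 10.1 | 4.9 |
| 80.0 | 16.0 | 7.9 |

(readings scatter by 1 percentage point)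

- free catalyst is single-handed; left-handed substrate and right-handed substrate are mirror images of each other, charged as a racemate, each of them at the stated concentration
- the numbers in the tables scatter with a standard deviation of 1 percentage point
- at the start none of the gas is in solution
- an excess is the difference of the two amounts in percent of their sum
- an excess is below zero if the other one leads
- no earlier run changes the charge of free catalyst; that part of a forecast is a guess

* the flask that ends with the higher excess of left-handed product over right-handed product in the product, or "neither" when 2 percentage points or less lies between them (eta / delta / neither)
* excess of left-handed product over right-handed product in the product at the end, eta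
* excess of left-handed product over right-handed product in the product at the end, delta

The two substrates and the two products add up to what was charged, so the sum of the products climbs towards 100% of the charge, whatever their difference does.

In teal that sum rises at 0.204 /h up to 15.0 min and at 0.267 /h between 60.0 min and 80.0 min. Per unit of substrate still present, the late slope gives:

kt = 0.331 /h

Scaling this with the free catalyst, which is a guess, gives for eta:

ke = 0.663 /h

On this estimate the knee of the curve, where 10.0% of the substrate stays, comes at 3.47 h, and by 6.0 h hardly any is left. Eta and delta have the same charge, so up to 6.0 h they are one curve. After that delta stands on for the idle time, the hours it sits with its product nearly made: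

W = 19.0 h

The excess in teal falls from 56.3% in the readings up to 40.0 min to 34.2% in the later ones. I read this as left-handed product turning into its mirror image (product racemization), with a level of zero excess. The reading gives a halving time of

h = 0.966 h

That figure is loose, so eta's level stays open. Taken at 4 times that halving time, W divides the excess by 30.2. My reckoning is therefore eta ahead and delta close to zero.

The forecast gave 25% for eta and 19% for delta, with eta ahead, taking “an intermediate case, with the late conversion lowering delta somewhat”.

The flask gives 15.5% for eta and 0.467% for delta, with eta ahead.

    gas ⇌ reagent, rate k1*(csat - [reagent]) (kL = 0.690 /h)
    left-handed product ⇌ right-handed product (k = 0.0910 /h)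
    reagent + free catalyst + right-handed substrate → free catalyst + right-handed product (k = 84000 /M²/h)
    left-handed substrate + racemization catalyst ⇌ right-handed substrate + racemization catalyst, rate k4*[racemization catalyst]*[left-handed substrate] forward; the back reaction follows from the equilibrium constant (k = 360 /M/h)
    reagent + free catalyst + left-handed substrate → free catalyst + left-handed product (k = 1.80 × 10⁵ /M²/h)

Delta read early, at 6.0 h, stands at 15.5%, with 1.7% of its left-handed and 3.5% of its right-handed substrate left. The idle time W then takes that same flask down to 0.467%, a division by 33.2. Over W that is on average one halving of the excess every 3.76 h.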